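**Plan**

- Each benzene ring is numbered C1 (OMe), C2 (Me), C3 (OH), C4 (acetyl), C5 (OH), C6 (carrying the bridging CH2).
- Backwards, the four phenolic O–H bonds become ethyl ethers. The two C4–acetyl bonds and the two O–CH3 bonds are cut next, then C1–C2 and C3–C4 of each ring (C1–C6 is broken and re-formed in the same step). Last, the two cyclobutenones are cut back to glutaryl dichloride and ethoxyacetylene.
- The enabling feature: the C2(Me)–C3(O) pair is the imprint of a 1-alkoxypropyne, and C1, C6, C5, C4 are the carbonyl, sp3, alkoxy-bearing and vinylic carbons of a 3-alkoxycyclobut-2-enone whose sp3 carbon holds the bridge. The carbonyl carbon emerges as the only free phenol, at C1, where the methyl ether is needed.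
- Forwards, both four-membered rings are made in one twofold ketene–ynol ether [2+2] step, and both benzene rings then arise together in a twofold benzannulation. O-methylation, C-acetylation and removal of the ethyl groups follow.
- The target has no stereocentre; the two sp3 centres of the biscyclobutenone form without control and vanish on ring opening.

Key step: step 2

Assumption: the two ends of the linking chain are taken to react independently, so the short-lived intermediates of the twofold steps are written in their symmetric twofold form. The stereocentres of the cyclobutenone and cyclohexadienone intermediates are uncontrolled mixtures, written without configuration because all are erased before the first aromatic compound.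

Remark on stoichiometry: steps 1 and 2 are twofold cycloadditions, each of which builds two molecules of the alkyne into one molecule of the bis-electrophile (1 + 2 × 2 → 6 + 2 HCl; 6 + 2 × 7 → 12). The first alkyne molecule stands on the Reactants line under its number and the second on the line of reagents that add atoms. Steps 3 and 4 likewise build in two molecules of MeI and of AcCl, and step 5 removes four ethyl groups.

**Route**

Step 1
Reactants: 1 glutaryl dichloride; 2 ethoxyacetylene
Product: 6 4,4'-methylenebis(3-ethoxycyclobut-2-en-1-one), via ketene acid chloride 3 (not isolated), via monocyclobutenone acid chloride 4 (not isolated), via monocyclobutenone ketene 5 (not isolated)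
Conditions: 2 (5 equiv), Et3N (2.4 equiv, slow addition), Et2O, 0 °C → rt
Reagents that add atoms: ethoxyacetylene (second molecule of 2), C#COCC
Why: Dehydrochlorination of each acyl chloride terminus by Et3N gives an aldoketene that the excess ynol ether traps in a ketene–alkyne [2+2] cycloaddition, once at each end and so with two molecules of 2 in all, the unsubstituted alkyne carbon bonding to the ketene carbonyl carbon so that ethoxy ends at C3 and the chain at C4 of each cyclobutenone; slow addition of the base keeps the ketene concentration low and the two new stereocentres need no control.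

Step 2
Reactants: 6 4,4'-methylenebis(3-ethoxycyclobut-2-en-1-one); 7 1-ethoxyprop-1-yne
Product: 12 2,2'-methylenebis(3,5-diethoxy-6-methylphenol), via bis(vinylketene) 8 (not isolated), via bis(4-vinylcyclobutenone) 9 (not isolated), via bis(dienylketene) 10 (not isolated), via bis(cyclohexadienone) 11 (not isolated)
Conditions: 7 (6 equiv), added in three portions, toluene, 110 °C, sealed tube; then KOH, MeOH, rt
Reagents that add atoms: 1-ethoxyprop-1-yne (second molecule of 7), CC#COCC
Why: Heat opens each 4-alkyl-3-ethoxycyclobutenone by four-electron electrocyclic cleavage of the C(=O)–C(sp3) bond to a vinylketene, whose ketene carbon is attacked by the methyl-bearing carbon of one molecule of the ynol ether in a [2+2] cycloaddition to give a 4-vinylcyclobutenone; this reopens to a dienylketene that cyclises and tautomerises to the phenol, the sequence known as the Danheiser benzannulation of cyclobutenones with alkoxyalkynes, run here at both cyclobutenones so that two molecules of 7 are taken up. Each benzene ring closes by a thermal six-electron electrocyclisation of the (Z)-dienylketene, which joins the ketene carbon (C1) to the former sp3 carbon (C6) after the [2+2] step has made C1–C2 and C3–C4. No stereocentre is formed, and the two sp3 centres of 6 disappear at the first ring opening, so both diastereomers converge. The step needs one regiochemistry in the [2+2] addition, and the polarisation of the ynol ether secures it: its oxygen-free carbon is the nucleophile and bonds to the electrophilic ketene carbon, which places methyl at C2 beside the new hydroxyl and ethoxy at C3. The 3-ethoxy group of the cyclobutenone is a spectator that should slow ring opening, hence 110 °C and an excess of 7 added in portions to offset its own thermal loss; the closing KOH/MeOH treatment should cleave any aryl ester formed when product phenol captures a ketene.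

Step 3
Reactants: 12 2,2'-methylenebis(3,5-diethoxy-6-methylphenol)
Product: 13 bis(4,6-diethoxy-2-methoxy-3-methylphenyl)methane
Conditions: MeI, K2CO3, DMF, rt
Reagents that add atoms: iodomethane, CI
Why: Williamson etherification: the two C1 hydroxyls are the only acidic sites of 12, so the methyl groups go onto exactly the oxygens that are methylated in the target.

Step 4
Reactants: 13 bis(4,6-diethoxy-2-methoxy-3-methylphenyl)methane
Product: 14 bis(3-acetyl-2,4-diethoxy-6-methoxy-5-methylphenyl)methane
Conditions: AcCl, SnCl4, CH2Cl2, −20 → 0 °C
Reagents that add atoms: acetyl chloride, CC(Cl)=O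
Why: Friedel–Crafts acylation: each ring has a single unsubstituted carbon, C4, activated by two ortho ethoxy groups and a para methoxy group, the first acetyl deactivates its own ring so that one enters per ring, and SnCl4 at low temperature should spare the ethers and the diarylmethane bridge.

Step 5
Reactants: 14 bis(3-acetyl-2,4-diethoxy-6-methoxy-5-methylphenyl)methane
Product: 15 mallotophenone
Conditions: AlCl3 (excess), CH2Cl2, 0 °C → rt; then aq. HCl
Reagents that add atoms: none
Why: Chelation-controlled dealkylation of ortho-alkoxy aryl ketones by AlCl3: aluminium held between the ketone oxygen and a neighbouring ethoxy oxygen in a six-membered chelate lets chloride remove the ethyl group as chloroethane, the labile aluminium phenoxide–ketone chelate should let the acetyl turn and activate the second ethoxy group, and the C1 methoxy group has no adjacent carbonyl and is not activated in this way.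

**Compound list**

1 | glutaryl dichloride (pentanedioyl dichloride) | O=C(Cl)CCCC(Cl)=O | starting material
2 | ethoxyacetylene (ethoxyethyne) | C#COCC | starting material
3 | 5-oxopent-4-enoyl chloride (ketene acid chloride) | O=C=CCCC(Cl)=O | intermediate
4 | 3-(2-ethoxy-4-oxocyclobut-2-en-1-yl)propanoyl chloride, racemic | CCOC1=CC(=O)C1CCC(Cl)=O | intermediate
5 | 3-(2-ethoxy-4-oxocyclobut-2-en-1-yl)prop-1-en-1-one, racemic | CCOC1=CC(=O)C1CC=C=O | intermediate
6 | 4,4'-methylenebis(3-ethoxycyclobut-2-en-1-one), meso and racemic forms together | CCOC1=CC(=O)C1CC1C(=O)C=C1OCC | intermediate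
7 | 1-ethoxyprop-1-yne | CC#COCC | starting material
8 | (3Z,6Z)-3,7-diethoxynona-1,3,6,8-tetraene-1,9-dione, the bis(vinylketene) | O=C=C/C(OCC)=C/C/C=C(OCC)/C=C=O | intermediate
9 | 4,4'-[(1Z,4Z)-1,5-diethoxypenta-1,4-diene-1,5-diyl]bis(3-ethoxy-2-methylcyclobut-2-en-1-one), the bis(4-vinylcyclobutenone), ring stereocentres undefined | CCOC1=C(C)C(=O)C1/C(OCC)=C/C/C=C(OCC)/C1C(=O)C(C)=C1OCC | intermediate
10 | (3E,5Z,8Z,10E)-3,5,9,11-tetraethoxy-2,12-dimethyltrideca-1,3,5,8,10,12-hexaene-1,13-dione, the bis(dienylketene) in the geometry that can cyclise | O=C=C(C)/C(OCC)=C\C(OCC)=C\C/C=C(OCC)/C=C(OCC)\C(C)=C=O | intermediate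
11 | 6,6'-methylenebis(3,5-diethoxy-2-methylcyclohexa-2,4-dien-1-one), stereocentres undefined | O=C1C(C)=C(OCC)C=C(OCC)C1CC1C(=O)C(C)=C(OCC)C=C1OCC | intermediate
12 | 2,2'-methylenebis(3,5-diethoxy-6-methylphenol) | CCOc1cc(OCC)c(Cc2c(O)c(C)c(OCC)cc2OCC)c(O)c1C | intermediate
13 | bis(4,6-diethoxy-2-methoxy-3-methylphenyl)methane | CCOc1cc(OCC)c(Cc2c(OC)c(C)c(OCC)cc2OCC)c(OC)c1C | intermediate
14 | bis(3-acetyl-2,4-diethoxy-6-methoxy-5-methylphenyl)methane | CCOc1c(C)c(OC)c(Cc2c(OC)c(C)c(OCC)c(C(C)=O)c2OCC)c(OCC)c1C(C)=O | intermediate
15 | mallotophenone, bis(3-acetyl-2,4-dihydroxy-6-methoxy-5-methylphenyl)methane | COc1c(C)c(O)c(C(C)=O)c(O)c1Cc1c(O)c(C(C)=O)c(O)c(C)c1OC | target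

**Count**

Total step count: 5. Longest linear sequence: 5 steps (1 → 6 → 12 → 13 → 14 → 15).

**Steps most likely to fail**

Step 2. Electrocyclic opening of the vinylogous-ester cyclobutenone may be slower than the thermal retro-ene fragmentation of the ethyl ynol ether, and phenol already formed may capture vinylketene of a second molecule and divert material into oligomeric esters. The fallback replaces the ynol ether by a siloxyalkyne that cannot fragment in this way and allows a bath of 140–150 °C. Triisopropyl(prop-1-yn-1-yloxy)silane F1 would be made from commercial 1-propynyllithium by oxidation to the lithium ynolate with LiOOt-Bu (from t-BuOOH and LiN(SiMe3)2) and O-silylation with i-Pr3SiCl. Heating 6 with F1 in toluene, followed by the same KOH/MeOH treatment, should give 2,2'-methylenebis[3-ethoxy-6-methyl-5-(triisopropylsilyloxy)phenol] F2 with the same regiochemistry. Methylation of the two free phenols (MeI, K2CO3, acetone) gives bis[6-ethoxy-2-methoxy-3-methyl-4-(triisopropylsilyloxy)phenyl]methane F3. Desilylation with in-situ O-ethylation (CsF, EtI, DMF) then returns to the route at 13.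

Step 1. The half-reacted diacid chloride may be diverted before the second cycloaddition, by intramolecular O-acylation onto the remaining acyl chloride or by ketene dimerisation. The fallback builds the two cyclobutenones one after the other, setting out from 2 and purchased 5-tert-butoxy-5-oxopentanoic acid F4. The acid is converted under neutral conditions (1-chloro-N,N,2-trimethylprop-1-en-1-amine, CH2Cl2) into tert-butyl 5-chloro-5-oxopentanoate F5. Treatment with Et3N and 2 gives tert-butyl 3-(2-ethoxy-4-oxocyclobut-2-en-1-yl)propanoate F6. Anhydrous CF3CO2H in CH2Cl2 frees 3-(2-ethoxy-4-oxocyclobut-2-en-1-yl)propanoic acid F7. The same chloroenamine turns F7 into acid chloride 4, now as a discrete compound, and a second Et3N/2 cycloaddition rejoins the route at 6.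

Step 5. Chemoselectivity may be lost in either direction: the reaction may stall after one dealkylation per ring, or the hindered C1 methyl ether may be cleaved as well. The fallback gives up the differentiation and restores it by hydrogen bonding. From 14, exhaustive dealkylation with BBr3 (CH2Cl2, −78 °C → rt) gives bis(3-acetyl-2,4,6-trihydroxy-5-methylphenyl)methane F8. Controlled O-methylation (Me2SO4, one equivalent per ring, K2CO3, acetone) should then take place at the hydroxyl para to each acetyl group, which is the most acidic and is not tied to the ketone by a hydrogen bond, the known selectivity of 2,4,6-trihydroxyaryl ketones. This arrives directly at 15.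

Further compounds
F1 | step 2 | triisopropyl(prop-1-yn-1-yloxy)silane | CC#CO[Si](C(C)C)(C(C)C)C(C)C
F2 | step 2 | 2,2'-methylenebis[3-ethoxy-6-methyl-5-(triisopropylsilyloxy)phenol] | Oc1c(C)c(O[Si](C(C)C)(C(C)C)C(C)C)cc(OCC)c1Cc1c(OCC)cc(O[Si](C(C)C)(C(C)C)C(C)C)c(C)c1O
F3 | step 2 | bis[6-ethoxy-2-methoxy-3-methyl-4-(triisopropylsilyloxy)phenyl]methane | COc1c(C)c(O[Si](C(C)C)(C(C)C)C(C)C)cc(OCC)c1Cc1c(OCC)cc(O[Si](C(C)C)(C(C)C)C(C)C)c(C)c1OC
F4 | step 1 | 5-tert-butoxy-5-oxopentanoic acid | CC(C)(C)OC(=O)CCCC(=O)O
F5 | step 1 | tert-butyl 5-chloro-5-oxopentanoate | CC(C)(C)OC(=O)CCCC(=O)Cl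
F6 | step 1 | tert-butyl 3-(2-ethoxy-4-oxocyclobut-2-en-1-yl)propanoate, racemic | CCOC1=CC(=O)C1CCC(=O)OC(C)(C)C
F7 | step 1 | 3-(2-ethoxy-4-oxocyclobut-2-en-1-yl)propanoic acid, racemic | CCOC1=CC(=O)C1CCC(=O)O
F8 | step 5 | bis(3-acetyl-2,4,6-trihydroxy-5-methylphenyl)methane | CC(=O)c1c(O)c(C)c(O)c(Cc2c(O)c(C)c(O)c(C(C)=O)c2O)c1O
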